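**Retrosynthetic overview**
1. 18 ⇒ 16: cut C3–C11, C12–C13 and the C–OH bond in one operation. C3 of the β‑diketone is turned into an enolonium carbon and is attacked by the C=C of the endo C7 prenyl group. The seven‑membered rings and the cyclopentane form last.
2. 16 ⇒ 10: the endo C7 prenyl group comes from a hydroxy‑adamantane aldol cage by retro‑aldol opening, alkenyl addition and deoxygenation.
3. 10 ⇒ 9 ⇒ 8: the cage arises from a dearomatised triketone by Michael addition (C1–C8, closes ring B) and aldol reaction (temporary C3–C10 bond). The spare enal arm is trimmed to the C3 prenyl group by loss of CO.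
4. 8 ⇒ 6 + 7: asymmetric allylation desymmetrises the arene. C5 is the only catalyst‑set stereocentre.
5. 6 ⇒ 4 + two units of 3. Ring order: ring A (from the arene), ring B, temporary aldol cage, then seven‑membered rings and cyclopentane.

**Atom labels.** Ring A is C1(benzoyl)–C2(=O)–C3–C4(=O)–C5(geranyl)–C9(=O, bridge). Ring B is C1–C8(Me2)–C7–C6–C5–C9. C10 is the carbon on C7 that ends as the bridge CH2. C11 is the CH bonded to C3 in 18. C12 is the ring CMe2. C13 is the CH bearing CMe2OH. C14 is the CH2 on C3.

**Assumption.** The (R,R) Trost ligand is taken to give the drawn C5 configuration. If the sense is opposite, the (S,S) ligand is used.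

Step 1
Reactants: 1 diethyl 2-(propan-2-ylidene)malonate
Product: 2 2-(propan-2-ylidene)propane-1,3-diol
Conditions: i-Bu2AlH (4.5 equiv), CH2Cl2, −78 → 0 °C; aq. Rochelle salt
Reagents that add atoms: none
Why: Hydride reduction of esters, in which i-Bu2AlH adds 1,2 to both ester groups faster than it adds in conjugate fashion to the tetrasubstituted alkene, so the allylic diol forms and no stereocentre is created.

Step 2
Reactants: 2 2-(propan-2-ylidene)propane-1,3-diol
Product: 3 2-(hydroxymethyl)-3-methylbut-2-enal
Conditions: MnO2 (8 equiv), CH2Cl2, 0 °C → rt, stopped at full conversion of 2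
Reagents that add atoms: none
Why: Allylic alcohol oxidation with MnO2, where the first oxidation gives an electron-poor enal whose remaining CH2OH is oxidised much more slowly, so the mono-aldehyde can be collected and no stereocentre is created.

Step 3
Reactants: 3 2-(hydroxymethyl)-3-methylbut-2-enal (2.2 equiv); 4 2,4,6-trihydroxybenzophenone
Product: 6 3,5-bis(2-formyl-3-methylbut-2-enyl)-2,4,6-trihydroxybenzophenone, via allylic mesylate 5 (not isolated)
Conditions: MsCl, Et3N, CH2Cl2, −20 °C; the cold solution is added to 4, K2CO3, THF/H2O, 0 °C → rt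
Reagents that add atoms: none
Why: Mesylation followed by double phenolate C-alkylation (SN2 at an activated allylic carbon), in which the two unsubstituted ring carbons are the most nucleophilic sites and re-aromatisation after each alkylation makes C-alkylation irreversible, giving the mirror-symmetric 3,5-disubstituted arene without a stereocentre.

Step 4
Reactants: 6 3,5-bis(2-formyl-3-methylbut-2-enyl)-2,4,6-trihydroxybenzophenone; 7 geranyl acetate
Product: 9 enal-bearing hydroxy-adamantane cage (C1 benzoyl; C3 2-formyl-3-methylbut-2-enyl; C5 geranyl; C8 gem-dimethyl; C10 carbinol bridging C3 and C7), via dearomatised triketone 8 (not isolated)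
Conditions: Pd2(dba)3·CHCl3 (2.5 mol %), (R,R)-DACH-phenyl Trost ligand (6 mol %), Et3N (0.2 equiv), CH2Cl2, −10 °C; then solvent swap to THF, conc. aq. HCl (0.5 equiv), 0 °C → rt
Reagents that add atoms: geranyl acetate, CC(C)=CCC/C(C)=C/COC(C)=O
Why: Proposed new method: zerovalent palladium ionises 7 to a π-geranyl complex, which the acidic mirror-symmetric arene 6 attacks at the unhindered allyl terminus through one of its two identical (homotopic) alkylated ring carbons, O-allylation being reversible, so there is no regiochemical choice and the ligand pocket alone fixes C5 (closest known chemistry: Tsuji–Trost asymmetric allylic alkylation of prochiral 1,3-dicarbonyl nucleophiles and palladium-catalysed allylic dearomatisation of phenols and acylphloroglucinols); acid then drives a reversible Michael addition of the benzoyl-bearing enol carbon to the protonated enal arm on C5 (C1–C8) and an aldol of C3 onto the freed aldehyde, and since all three tethers must lie on one face of ring A the cage fixes C1, C3 and C7 (C7–C10 bond endo) relative to C5, while closure through C3 first would end in a triacyl carbinol that reverts, and the C10 carbinol configuration is not controlled and is erased in step 7.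

Step 5
Reactants: 9 enal-bearing hydroxy-adamantane cage
Product: 10 hydroxy-adamantane cage with C3 prenyl and C5 geranyl
Conditions: [IrCl(cod)]2 (5 mol %), PPh3 (10 mol %), 1,4-dioxane, reflux
Reagents that add atoms: none
Why: Tsuji–Wilkinson-type catalytic decarbonylation, in which the only free formyl group is the enal on the C3 arm (the other aldehyde is locked as the C10 carbinol), so C–H insertion, CO extrusion and reductive elimination give the CH=CMe2 group, which has no alkene geometry to lose, and no stereocentre is touched.

Step 6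
Reactants: 10 hydroxy-adamantane cage with C3 prenyl and C5 geranyl; 11 2-methylprop-1-enylmagnesium bromide
Product: 14 bicyclic bis-acetate (C4 enol acetate; C10 allylic acetate on the endo C7 side chain), via endo-aldehyde 12 (not isolated), via allylic alcohol 13 (not isolated)
Conditions: CeCl3 (anhydrous, 4 equiv), 11 (4 equiv), THF, −78 → 0 °C; then Ac2O, DMAP, 0 °C → rt
Reagents that add atoms: 2-methylprop-1-enylmagnesium bromide, CC(C)=C[Mg]Br; acetic anhydride, CC(=O)OC(C)=O
Why: Retro-aldol opening followed by organocerium 1,2-addition and O-acetylation, in which the first equivalent deprotonates the C10 alcohol, the alkoxide opens to the C3 enolate and the endo C7 aldehyde, and the weakly basic alkenylcerium adds to that aldehyde faster than C7 can epimerise or the hindered non-enolisable ketones can react, so C7 stays endo, and the new C10 stereocentre is uncontrolled and is removed in step 7.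

Step 7
Reactants: 14 bicyclic bis-acetate
Product: 16 1-benzoyl-5-geranyl-4-hydroxy-8,8-dimethyl-3,7-diprenylbicyclo[3.3.1]non-3-ene-2,9-dione with the C7 prenyl group endo, via enol acetate 15 (not isolated)
Conditions: Pd(PPh3)4 (10 mol %), HCO2NH4, 1,4-dioxane, 90 °C; then K2CO3 (cat.), MeOH, 0 °C
Reagents that add atoms: none
Why: Tsuji formate hydrogenolysis of an allylic acetate followed by methanolysis of the enol acetate, in which the neopentyl, concave C10 terminus cannot carry palladium, so the metal sits at the CMe2 end and hydride is delivered to C10 to give CH2–CH=CMe2, the enol acetate keeps C3 from attacking the π-allyl complex, and C1, C5 and C7 are untouched.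

Step 8
Reactants: 16 endo-7-prenyl bicyclic β-diketone
Product: 18 CNP0164095.1 (target), via iodane enol ether 17 (not isolated)
Conditions: PhI(OCOCF3)2 (1.1 equiv), NaHCO3 (2.5 equiv), (CF3)2CHOH/H2O 20:1, −20 → 0 °C
Reagents that add atoms: water, O
Why: Proposed new method: ligand exchange of the C4 enol with PhI(OCOCF3)2 gives the trivalent-iodine enol ether 17, in which C3, normally the nucleophilic carbon of the β-diketone, becomes an enolonium-type electrophile; the nucleophilic CH terminus C11 of the endo C7 prenyl group, held about 3 Å under C3, displaces iodobenzene, the tertiary C12 cation is captured 5-exo by C13 of the C3 prenyl group and the last tertiary cation by water; C3 is fixed by the tether, C11 by the CMe2 end of the prenyl group turning away from the C8 methyls towards C4/C6, and C13 by placing the cationic CMe2 group on the convex face of the forming cyclopentane, while the bridgehead geranyl group cannot reach C3 (closest known chemistry: α-umpolung of 1,3-dicarbonyls through trivalent-iodine enolonium species, oxidative cyclisations of prenylated acylphloroglucinols with trivalent manganese, and cation–olefin polycyclisation in fluorinated alcohols).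

**Compound list**
1 | diethyl 2-(propan-2-ylidene)malonate | CCOC(=O)C(=C(C)C)C(=O)OCC | starting material
2 | 2-(propan-2-ylidene)propane-1,3-diol | CC(C)=C(CO)CO | intermediate
3 | 2-(hydroxymethyl)-3-methylbut-2-enal | CC(C)=C(CO)C=O | intermediate
4 | 2,4,6-trihydroxybenzophenone | O=C(c1ccccc1)c1c(O)cc(O)cc1O | starting material
5 | (2-formyl-3-methylbut-2-enyl) methanesulfonate (not isolated) | CC(C)=C(COS(C)(=O)=O)C=O | intermediate
6 | 3,5-bis(2-formyl-3-methylbut-2-enyl)-2,4,6-trihydroxybenzophenone | O=C(c1ccccc1)c1c(O)c(CC(C=O)=C(C)C)c(O)c(CC(C=O)=C(C)C)c1O | intermediate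
7 | geranyl acetate | CC(C)=CCC/C(C)=C/COC(C)=O | starting material
8 | dearomatised triketone, quaternary C5 bearing geranyl and one enal arm (not isolated) | CC(C)=CCC/C(C)=C/C[C@@]1(CC(C=O)=C(C)C)C(=O)C(CC(C=O)=C(C)C)=C(O)C(C(=O)c2ccccc2)=C1O | intermediate
9 | enal-bearing hydroxy-adamantane cage (C10 carbinol epimers) | CC(C)=CCC/C(C)=C/C[C@@]12C[C@H]3C(O)[C@@](CC(C=O)=C(C)C)(C1=O)C(=O)[C@@](C(=O)c1ccccc1)(C2=O)C3(C)C | intermediate
10 | hydroxy-adamantane cage with C3 prenyl and C5 geranyl | CC(C)=CCC/C(C)=C/C[C@@]12C[C@H]3C(O)[C@@](CC=C(C)C)(C1=O)C(=O)[C@@](C(=O)c1ccccc1)(C2=O)C3(C)C | intermediate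
11 | 2-methylprop-1-enylmagnesium bromide | CC(C)=C[Mg]Br | starting material
12 | ring-opened endo C7 aldehyde (not isolated) | CC(C)=CCC/C(C)=C/C[C@]12C[C@@H](C=O)C(C)(C)[C@](C(=O)c3ccccc3)(C1=O)C(=O)C(CC=C(C)C)=C2O | intermediate
13 | C10 allylic alcohol, epimers (not isolated) | CC(C)=CCC/C(C)=C/C[C@]12C[C@@H](C(O)C=C(C)C)C(C)(C)[C@](C(=O)c3ccccc3)(C1=O)C(=O)C(CC=C(C)C)=C2O | intermediate
14 | bicyclic bis-acetate | CC(C)=CCC/C(C)=C/C[C@]12C[C@@H](C(OC(C)=O)C=C(C)C)C(C)(C)[C@](C(=O)c3ccccc3)(C1=O)C(=O)C(CC=C(C)C)=C2OC(C)=O | intermediate
15 | C4 enol acetate of 16 (not isolated) | CC(C)=CCC/C(C)=C/C[C@]12C[C@@H](CC=C(C)C)C(C)(C)[C@](C(=O)c3ccccc3)(C1=O)C(=O)C(CC=C(C)C)=C2OC(C)=O | intermediate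
16 | endo-7-prenyl bicyclic β-diketone | CC(C)=CCC/C(C)=C/C[C@]12C[C@@H](CC=C(C)C)C(C)(C)[C@](C(=O)c3ccccc3)(C1=O)C(=O)C(CC=C(C)C)=C2O | intermediate
17 | trivalent-iodine enol ether of 16 (not isolated) | CC(C)=CCC/C(C)=C/C[C@]12C[C@@H](CC=C(C)C)C(C)(C)[C@](C(=O)c3ccccc3)(C1=O)C(=O)C(CC=C(C)C)=C2OI(c2ccccc2)OC(=O)C(F)(F)F | intermediate
18 | CNP0164095.1 | CC(C)=CCC/C(C)=C/C[C@@]12C[C@H]3C[C@H]4C(C)(C)[C@H](C(C)(C)O)C[C@]4(C1=O)C(=O)[C@@](C(=O)c1ccccc1)(C2=O)C3(C)C | target

**Total steps:** 8. **Longest linear sequence:** 8 (1 → 2 → 3 → 6 → 9 → 10 → 14 → 16 → 18).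

**Steps most likely to fail**

Step 8 (enolonium bicyclisation). C3 may simply be oxygenated, or the last cation may lose a proton. The fallback sets out from 16 and returns at 18, replacing the two-electron iodane chemistry with a halogen-atom-transfer radical cascade. N-Chlorosuccinimide chlorinates C3 to give the tertiary α-chloro-β-diketone F1. CuCl with tris(2-pyridylmethyl)amine then abstracts chlorine. The C3 radical adds to C11, the C12 radical closes 5-exo onto C13, and chlorine is returned to give the caged tertiary chloride F2. Solvolysis of F2 with AgBF4 in aqueous acetone gives 18.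

Step 4 (desymmetrising allylation and cage closure). The enantioselectivity is untested, and O- or over-allylation may intervene. The fallback sets out from 6 and returns at 9, moving the source of chirality from catalysis to resolution. Allylation with 7 and Pd(PPh3)4, followed by the same HCl closure, gives the racemic cage F3. Esterification of the C10 alcohol with (S)-O-methylmandelic acid (DCC, DMAP) and chromatographic separation gives the mandelate of the wanted enantiomer F4. K2CO3 in MeOH removes the ester, and brief HCl/THF treatment re-closes any opened aldol to give 9.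

Step 5 (decarbonylation of a hindered tetrasubstituted enal at reflux). The reaction may be too slow, or the cage may open. The fallback sets out from 4 and returns at 10, and never installs the second enal arm. C-Geranylation of 4 with geranyl bromide (aq. KOH) gives 3-geranyl-2,4,6-trihydroxybenzophenone F5. C-Prenylation with prenyl bromide gives 3-geranyl-5-prenyl-2,4,6-trihydroxybenzophenone F6. Alkylative dearomatisation with mesylate 5, using a cinchona-derived phase-transfer catalyst and Cs2CO3, gives the dearomatised triketone F7 together with its regioisomer alkylated at the prenyl-bearing carbon. HCl/THF closure and chromatography of the two cages gives 10.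

**Further compounds**
F1 | step 8 | 3-chloro-3-prenyl bicyclic trione (C3 epimers, stereocentre lost in the radical) | CC(C)=CCC/C(C)=C/C[C@]12C[C@@H](CC=C(C)C)C(C)(C)[C@](C(=O)c3ccccc3)(C1=O)C(=O)C(Cl)(CC=C(C)C)C2=O
F2 | step 8 | tertiary chloride analogue of 18 | CC(C)=CCC/C(C)=C/C[C@@]12C[C@H]3C[C@H]4C(C)(C)[C@H](C(C)(C)Cl)C[C@]4(C1=O)C(=O)[C@@](C(=O)c1ccccc1)(C2=O)C3(C)C
F3 | step 4 | racemic enal-bearing hydroxy-adamantane cage | CC(C)=CCC/C(C)=C/CC12CC3C(O)C(CC(C=O)=C(C)C)(C1=O)C(=O)C(C(=O)c1ccccc1)(C2=O)C3(C)C
F4 | step 4 | (S)-O-methylmandelate of 9 | CC(C)=CCC/C(C)=C/C[C@@]12C[C@H]3C(OC(=O)[C@@H](OC)c4ccccc4)[C@@](CC(C=O)=C(C)C)(C1=O)C(=O)[C@@](C(=O)c1ccccc1)(C2=O)C3(C)C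
F5 | step 5 | 3-geranyl-2,4,6-trihydroxybenzophenone | CC(C)=CCC/C(C)=C/Cc1c(O)cc(O)c(C(=O)c2ccccc2)c1O
F6 | step 5 | 3-geranyl-5-prenyl-2,4,6-trihydroxybenzophenone | CC(C)=CCC/C(C)=C/Cc1c(O)c(CC=C(C)C)c(O)c(C(=O)c2ccccc2)c1O
F7 | step 5 | dearomatised triketone with C5 geranyl and enal arm and C3 prenyl | CC(C)=CCC/C(C)=C/C[C@@]1(CC(C=O)=C(C)C)C(=O)C(CC=C(C)C)=C(O)C(C(=O)c2ccccc2)=C1O
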